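**The task.** Count the reagent. A closed flask holds solid first end groups and second end groups, and its links are read over time.

| flask | solid first end groups | second end groups | remark | time |
|---|---|---|---|---|
| summer | 1 M | 0.50 equiv | run made earlier |  |
| dusk | 1 M | 2 equiv | run made earlier |  |
| autumn | 2 M | 1 equiv | run made earlier |  |
| flask | 1.0 M | 1.00 equiv |  | 15 d |

| run | time / d | links / % |
|---|---|---|
| summer | 1.25 | 9.3 |
| summer | 4.00 | 6.0 |
| summer | 8.00 | 7.4 |
| summer | 10.0 | 6.8 |
| summer | 15.0 | 6.7 |
| dusk | 1.25 | 21.4 |
| dusk | 4.00 | 24.6 |
| dusk | 8.00 | 24.0 |
| dusk | 10.0 | 24.1 |
| dusk | 15.0 | 22.9 |
| autumn | 3.00 | 11.3 |
| autumn | 6.00 | 14.0 |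
| autumn | 10.0 | 11.4 |
| autumn | 12.0 | 11.6 |
| autumn | 15.0 | 11.3 |

(scatter of a reading: 1 percentage point)

- at the start none of the solid first end groups is in solution
- what has only dissolved of solid first end groups counts as not reacted
- the reaction counts as stopped when no species that holds the solid first end groups changes by six tenths of a point or more over the second half of the time

- why nothing more happens at 15 d, or that something still does (for what has run out or reacted, a solid counts together with what of it has only dissolved) (forward and back rates have come level / the second end groups has run out first / all of the solid first end groups has reacted / it is still moving)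
- the links standing at 15 d, as a percentage of the solid first end groups charged

**Which number counts.** Time comes first: summer links read 6.0% at 4.00 d and 6.7% at 15.0 d, each good to 1 percentage point, so late in that run an error in time moves the reading little. The solid charge comes next: dusk holds 1 M and autumn 2 M, both with 2.00 M of second end groups, and their last readings average 23.7% and 11.4%, or 0.237 M and 0.228 M of links. Second end groups come last: from summer to dusk their equivalents rise by a factor of 4.00, and links by 3.40. That charge has to be known well.

**Link share.** Over their late readings, summer reads 0.139 and dusk 0.118 links per second end group charged. The flask, at 1.00 equiv, lies between those runs in equivalents, so this reckoning takes s = 0.129, the links standing per second end group charged, and expects 12.9%.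

**The forecast.** It gives 12.5% and forward and back rates have come level: “this is equilibrium, not exhaustion”.

**The flask.** At 15 d the outcome is: the second end groups has run out first, with 0% of that charge left and links at 14.3%.

    first end groups + second end groups → rings, rate k1*[first end groups] as long as [second end groups] is above zero (k = 0.680 h⁻¹)
    second end groups → decomposed reagent (k = 0.0630 h⁻¹)
    first end groups + second end groups → links (k = 1.70 M⁻¹ h⁻¹)
    solid first end groups ⇌ first end groups, rate k4*(cs4 - [first end groups]) while solid is left; crystals form when [first end groups] > cs4 (solubility = 0.780 M, k = 0.0180 h⁻¹)
    links → over-reaction product (k = 5.00 × 10⁻⁵ h⁻¹)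

In the flask, half of the turnover of second end groups to decomposed reagent up to 15 d is done by 0.266 d, sooner than half of the turnover of the dissolution of the solid, at 1.54 d. At 1.50 d the flask still holds 51.1% as solid while second end groups stand at 0%. Its link share comes to 0.143 against s of 0.129. A second flask with 0.250 equiv of second end groups should hold 3.22% by s, and it holds 2.99%.

The runs stem from a simulated flask on assumed constants.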